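## Structural features

Compound 30 is a type B polyprenylated acylphloroglucinol built on a bicyclo[3.3.1]nonane-2,4,9-trione. Ring A (C1, C2, C3, C4, C5, C9) holds the enolised β-triketone with the 3-hydroxybenzoyl group on C3. Ring B (C1, C8, C7, C6, C5, C9) holds the gem-dimethyl carbon C8 and the prenylated carbon C7. The rings share the bridgeheads C1 (prenyl) and C5 (geranyl) and the C9 ketone. Both bridgeheads are quaternary, and C1 is also bonded to the quaternary C8, so two fully substituted carbons are neighbours.

There are three stereocentres, (1S,5S,7S). C1 and C5 are tied to each other by the bicycle. C7 lies 1,3 to both, and its prenyl group is endo: it points towards ring A, cis to the C1–C2 and C5–C4 bonds.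

The fragile groups are the four trisubstituted alkenes (acid, electrophiles, unselective hydroboration or metathesis), the acidic and ambident triketone (retro-Claisen at the non-enolisable C9 array) and the free phenol.

The real difficulties are the congested C1–C8 bond, the kinetically set endo centre at C7, and absolute control of the bridgeheads.

The key step uses the fact that C8 carries no hydrogen. A cyclopentanone made of C5, C6, C7, C8 and C9 can therefore enolise only towards C5. Its C9 carbonyl then accepts C1 of a four-carbon unit that has been attached through C4 to C5. The C9 carbinol formed next to C1 is what a later 1,2-shift of C8 from C9 to C1 needs to turn the fused skeleton into rings A and B.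

## Logic of the disconnections

30 is traced to 29 by cutting the O–CH3 bond at C4 and the aryl O–Si bond. The triketone and the phenol stay masked through every organometallic step. The forward step must remove both groups in one basic hydrolysis without retro-Claisen cleavage.

29 is cut at the C3–C(aroyl) bond into 24 and 27; 27 goes back through 26 to 25. C3 carries the only acidic hydrogen left in 24, so the arene can come last. The forward step needs C-acylation of a hindered vinyl anion.

24 is cut at the CH2–CH bond of the C7 side chain and at C7–H, giving 21 and 22. C7 becomes trigonal, so the only non-bridgehead stereocentre disappears. The forward step must add hydrogen to C7 from the exo face and must touch only the 1,1-disubstituted alkene.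

21 is traced through 20 to 19 by exchanging the exocyclic carbon for oxygen and then reducing the ketone to the carbinol. This links the methylene carbon to the oxygen stereocentre that steers the annulation. The forward steps need a methylenation that picks the C7 ketone over the C9 ketone and the vinylogous ester.

19 is traced through 18 to 15 and 16 by cutting the C1–prenyl bond, and 15 to 13 by cutting the C3–Si bond. C1 is the only bridgehead C–H and sits between the C2 and C9 carbonyls. It is substituted while C7 is still a silyl ether, so no enolisable ketone competes. The forward step needs C3 blocked and the enol ether oxygen on C4.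

13 is traced to 12 by cutting the O–CH3 bond, and 12 to 10 by cutting C1–C8 and restoring C8–C9. The bridged skeleton becomes a cis-fused hydrindane whose six-membered ring is ring A. The forward step needs an oxidant that makes C1 electrophilic next to the C9 carbinol, and migration of C8, not C5.

10 is cut at C4–C5 and C1–C9 into 6 and 7. Ring A and two stereocentres are removed at once, and a monocyclic ketone remains. The forward step needs C-acylation of a tetrasubstituted enolate on the face away from the C7 oxygen, followed by aldol closure before proton transfer.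

6 is cut at the C5–CH2 bond into 3 and 4. The forward step is an alkylation at the only enolisable position; its facial outcome is not critical because C5 is re-formed in the next step.

3 is traced through 2 to 1 by removing the silyl group and the C7–H bond. An achiral dione remains. The forward step must distinguish two enantiotopic carbonyl faces.

## Other disconnections considered

Alternative 1: The cut is through C2–C3 and C4–C5 of ring A, leading from the enol ether A1 back to the bicyclo[3.1.1]heptane-6,7-dione A2 and an alkoxyacetylene.
- **Forward step:** a zerovalent nickel catalyst with a chiral phosphine would couple one carbonyl of A2 with the alkyne, break the C2–C5 bond by β-carbon elimination and close ring A by reductive elimination.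
- **In its favour:** A1 is the ethyl analogue of 21, with both quaternary bridgeheads already present. The blocking step, the hindered bridgehead alkylation and the C7 oxygen manipulations of the chosen route would all be unnecessary, and the absolute configuration would come from a catalyst. On these points it is the better plan.
- **Equal point:** which C–C bond of the attacked carbonyl breaks only decides where the ethoxy group ends up. Both positional isomers would converge once the enol ether is cleaved, so this selectivity matters less than the enol ether regiochemistry of the chosen route.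
- **Against it:** A2 is a cyclobutane-1,3-dione spanning two quaternary carbons, and its preparation is an open problem. A2 is achiral by a mirror plane and not meso in the strict sense, and its two carbonyls differ only through the distant CH2/CMe2 difference in the three-carbon bridge. The alkyne must also insert with its oxygen-bearing carbon towards C5, and three kinds of alkene can bind the metal.
- **Comparison:** the late intermediate is the same, the mechanism has less analogy than acylation, aldol and 1,2-shift, and the step count is better only if A2 is short to make.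

Alternative 2: The cut is the C5–C6 bond of ring B, leading from the trione A3 back to the monocyclic trione carbonate A4.
- **Forward step:** a zerovalent palladium catalyst with a chiral C2-symmetric diphosphine would ionise the allylic carbonate, and one of the two enantiotopic doubly activated carbons would attack the allyl terminus.
- **In its favour:** the hindered quaternary C1 is made by ordinary alkylation before any ring exists. The allyl unit has two identical termini, so there is no regiochemical question there. The C7 methylene arises directly, which would save steps 9 to 11. The bridgehead left for later is C5, next to a CH2 group, and geranylation there should be easier than the C1 prenylation of step 8. On these points it is the better plan.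
- **Equal points:** enol ether formation, hydroboration and coupling at C7, C3 aroylation and unmasking would still be needed, and the enol ether must again carry its oxygen on the correct carbon for the bridgehead step.
- **Against it:** the trione anion is ambident, so O-allylation competes, and the catalyst must discriminate two nucleophilic carbons that lie far from the allyl-bound ligand.
- **Comparison:** structure and step count are similar or slightly better, while the enantioselection is less predictable than an enzymatic carbinol relayed by substrate control.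

Alternative 3: The cut is the C1–C8 bond, leading from the aryl acetate A5 back to the dearomatised acylphloroglucinol A6 with a lavandulyl-type chain on C5.
- **Forward step:** Markovnikov activation of the isopropenyl group, by a protic acid or by a cobalt-hydride hydrogen-atom transfer followed by oxidation, would give the tertiary C8 cation, which enol carbon C1 traps.
- **In its favour:** it is by far the shortest plan. All carbons are in place, the C7 centre comes from the chiral pool, and the hardest bond of the molecule is formed directly. On step economy it is clearly better.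
- **Against it:** A6 has two stereocentres, C5 and C7, that must be set relative to each other in an alkylative dearomatisation while C7 sits on a flexible chain, and the wrong C5 epimer leads to the C7 epimer of the product. The cation can also be captured by enol oxygen or by C3. A protic acid will protonate the prenyl and geranyl alkenes as well; the cobalt variant should be more selective for the 1,1-disubstituted alkene.
- **Comparison:** the product is the same skeleton at the same oxidation level, the mechanism is cationic where the chosen route is anionic and oxidative, and the alternative is shorter but less predictable in all three stereocentres.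

Key step: step 4

Remark on the chemistry: the bicyclic compounds carry the core numbering of 30 (C1 and C5 bridgeheads, C9 bridge). Exo at C7 means pointing away from ring A, endo towards it. Geranyl is (2E)-3,7-dimethylocta-2,6-dien-1-yl and prenyl is 3-methylbut-2-en-1-yl.

Remark on the chemistry: 12 and 30 are enolised β-dicarbonyl compounds; one tautomer is drawn and the others interconvert freely.

Remark on the chemistry: the configurations of 6, 10 and 30 were checked against one another. Acylation anti to the (R)-silyloxy group gives the (5S) bridgehead of 30, and hydrogen delivery to the exo face of C7 gives the endo prenyl group, so no structure needed correction.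

## Steps

Step 1
Reactants: 1 2,2-dimethylcyclopentane-1,3-dione
Product: 2 (R)-3-hydroxy-2,2-dimethylcyclopentan-1-one
Conditions: (R)-selective (anti-Prelog) ketoreductase, NADP+ (cat.), i-PrOH, aq. phosphate buffer pH 7, 30 °C
Reagents that add atoms: none
Why: Enzymatic desymmetrising reduction: hydride from the cofactor is delivered to one of the two homotopic carbonyls and an anti-Prelog enzyme sets the (R)-carbinol, the future C7 oxygen. Mono-reduction is expected because the hydroxy ketone is a poorer substrate, and i-PrOH recycles the cofactor.

Step 2
Reactants: 2 (R)-3-hydroxy-2,2-dimethylcyclopentan-1-one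
Product: 3 (R)-3-(tert-butyldimethylsilyloxy)-2,2-dimethylcyclopentan-1-one
Conditions: TBSCl, imidazole, DMF, 23 °C
Reagents that add atoms: tert-butyldimethylsilyl chloride, CC(C)(C)[Si](C)(C)Cl
Why: Standard silylation of a secondary alcohol; the ether prevents retro-aldol opening of the β-hydroxy ketone under the strong bases that follow and provides the bulk that shields one ring face in steps 3 and 4.

Step 3
Reactants: 3 (R)-3-(tert-butyldimethylsilyloxy)-2,2-dimethylcyclopentan-1-one; 4 geranyl bromide
Product: 6 (3R,5R)-3-(tert-butyldimethylsilyloxy)-5-geranyl-2,2-dimethylcyclopentan-1-one (geranyl trans to the silyloxy group), via lithium enolate 5 (not isolated)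
Conditions: LiN(i-Pr)2 (LDA), THF, −78 °C; then 4, −78 → −20 °C
Reagents that add atoms: none
Why: Kinetic enolate alkylation: the ketone can enolise only towards the CH2 group, and the allylic bromide should enter anti to the silyloxy group. The configuration at this carbon is erased again in step 4, so its ratio is not critical.

Step 4
Reactants: 6 (3R,5R)-3-(tert-butyldimethylsilyloxy)-5-geranyl-2,2-dimethylcyclopentan-1-one; 7 diketene (4-methyleneoxetan-2-one)
Product: 10 (2R,3aR,7aR)-2-(tert-butyldimethylsilyloxy)-3a-geranyl-7a-hydroxy-1,1-dimethylhexahydro-1H-indene-4,6(5H)-dione (cis-fused; geranyl, hydroxyl and silyloxy on one face), via lithium enolate 8 (not isolated), via acyclic acyl enolate 9 (not isolated)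
Conditions: LiTMP, THF, −78 → 0 °C; then 7, −78 → −40 °C; aq. NH4Cl
Reagents that add atoms: none
Why: LiTMP removes the only α-hydrogen of 6 (C5–H, since C8 is quaternary) to give the tetrasubstituted enolate 8, which attacks the lactone carbonyl of 7 (C4) through carbon and forms C4–C5. Acyl–oxygen cleavage of the β-lactone releases the acetoacetyl unit as its terminal enolate 9 (C1=C2–OLi), not as the stabilised internal diketonate. Before proton transfer can occur, C1 adds to the adjacent C9 ketone and forms C1–C9, closing ring A as a six-membered ring in a 6-(enolexo)-exo-trig aldol; final proton transfer from C3 to the diketonate makes the cascade irreversible. The closest known reaction type is the diketene annulation of hindered cyclopentanone lithium enolates to fused β-hydroxy 1,3-diones. C5 is set by substrate control: 7 approaches the enolate face anti to the C7 silyloxy group (the gem-dimethyl group is symmetric), so geranyl ends up cis to the silyloxy group. C9 is set by the tether: the three-atom chain on C5 can reach the C9 carbonyl only from its own face, which gives the cis ring fusion. The step needs C- over O-acylation, which a lithium enolate in THF at low temperature favours with diketene, and it needs clean facial selection. Any C5 epimer is a diastereomer here and must be removed at 10 or at the latest at 19, because once C7 becomes trigonal it would be carried on as the enantiomer.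

Step 5
Reactants: 10 (2R,3aR,7aR)-2-(tert-butyldimethylsilyloxy)-3a-geranyl-7a-hydroxy-1,1-dimethylhexahydro-1H-indene-4,6(5H)-dione
Product: 12 7-exo-(tert-butyldimethylsilyloxy)-5-geranyl-8,8-dimethylbicyclo[3.3.1]nonane-2,4,9-trione (bridgeheads as in 30, C1–H), via iodonium ylide 11 (not isolated)
Conditions: PhI(OAc)2, KOH, MeOH, −30 → 23 °C; then 1 M HCl to pH 3
Reagents that add atoms: none
Why: Oxidative semipinacol-type ring expansion with trivalent iodine: the diketonate of 10 is converted into the C3 iodonium ylide 11, and after protonation and enolisation towards C1 the C9 alkoxide drives a 1,2-shift of C8 from C9 to C1 with loss of iodobenzene, giving the C9 ketone and the bicyclo[3.3.1] skeleton. The electron-rich tertiary alkyl carbon C8 should migrate in preference to the acyl-substituted C5, and the C1 configuration is dictated by the bicycle; this is the known ring expansion of fused hydroxy 1,3-diones.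

Step 6
Reactants: 12 7-exo-(tert-butyldimethylsilyloxy)-5-geranyl-8,8-dimethylbicyclo[3.3.1]nonane-2,4,9-trione
Product: 13 7-exo-(tert-butyldimethylsilyloxy)-5-geranyl-4-methoxy-8,8-dimethylbicyclo[3.3.1]non-3-ene-2,9-dione
Conditions: TMSCHN2, MeOH/toluene (1:4), 0 °C
Reagents that add atoms: (trimethylsilyl)diazomethane, C[Si](C)(C)C=[N+]=[N-]
Why: O-Methylation of the vinylogous acid by a diazomethane surrogate masks the dione for the lithiation steps. The C4–O isomer 13 is the one required because only in it does C1–H lie between the C2 and C9 carbonyls, the arrangement that permits bridgehead lithiation. The C2–O regioisomer that can form alongside is separable and returns to 12 on mild acid hydrolysis.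

Step 7
Reactants: 13 7-exo-(tert-butyldimethylsilyloxy)-5-geranyl-4-methoxy-8,8-dimethylbicyclo[3.3.1]non-3-ene-2,9-dione
Product: 15 7-exo-(tert-butyldimethylsilyloxy)-5-geranyl-4-methoxy-8,8-dimethyl-3-(trimethylsilyl)bicyclo[3.3.1]non-3-ene-2,9-dione, via 3-lithio enone 14 (not isolated)
Conditions: LiN(i-Pr)2 (LDA), TMSCl, THF, −78 °C
Reagents that add atoms: chlorotrimethylsilane, C[Si](C)(C)Cl
Why: Vinyl deprotonation with in situ C-silylation: because C1–H is shielded by the neighbouring CMe2 group, the amide base should remove the C3 vinyl hydrogen first (14), and the silyl group then blocks C3 so that step 8 can only take place at the bridgehead.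

Step 8
Reactants: 15 7-exo-(tert-butyldimethylsilyloxy)-5-geranyl-4-methoxy-8,8-dimethyl-3-(trimethylsilyl)bicyclo[3.3.1]non-3-ene-2,9-dione; 16 prenyl bromide
Product: 18 7-exo-(tert-butyldimethylsilyloxy)-5-geranyl-4-methoxy-8,8-dimethyl-1-prenyl-3-(trimethylsilyl)bicyclo[3.3.1]non-3-ene-2,9-dione, via bridgehead lithio compound 17 (not isolated)
Conditions: LiTMP, THF, −78 → −40 °C; then 16, −78 → 0 °C
Reagents that add atoms: none
Why: Bridgehead lithiation and alkylation: with C3 blocked, LiTMP removes C1–H, which is acidified inductively by the C2 and C9 carbonyls, and SN2 alkylation of 17 by the allylic bromide forms the quaternary C1 with retention, the only geometry the bicycle allows. The step is placed here because no enolisable ketone is present yet.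

Step 9
Reactants: 18 7-exo-(tert-butyldimethylsilyloxy)-5-geranyl-4-methoxy-8,8-dimethyl-1-prenyl-3-(trimethylsilyl)bicyclo[3.3.1]non-3-ene-2,9-dione
Product: 19 5-geranyl-7-exo-hydroxy-4-methoxy-8,8-dimethyl-1-prenylbicyclo[3.3.1]non-3-ene-2,9-dione
Conditions: TBAF, THF, 0 → 50 °C
Reagents that add atoms: none
Why: Fluoride-mediated desilylation removes both silicon groups in one operation: the C7 O–Si bond is cleaved and the vinylic C3–Si bond α to the carbonyl undergoes protodesilylation, which restores C3–H for step 15.

Step 10
Reactants: 19 5-geranyl-7-exo-hydroxy-4-methoxy-8,8-dimethyl-1-prenylbicyclo[3.3.1]non-3-ene-2,9-dione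
Product: 20 5-geranyl-4-methoxy-8,8-dimethyl-1-prenylbicyclo[3.3.1]non-3-ene-2,7,9-trione
Conditions: Dess–Martin periodinane, NaHCO3, CH2Cl2, 23 °C
Reagents that add atoms: none
Why: Buffered periodinane oxidation of a secondary alcohol spares the trisubstituted alkenes and the enol ether; the C7 oxygen stereocentre has done its work and is removed.

Step 11
Reactants: 20 5-geranyl-4-methoxy-8,8-dimethyl-1-prenylbicyclo[3.3.1]non-3-ene-2,7,9-trione
Product: 21 5-geranyl-4-methoxy-8,8-dimethyl-7-methylene-1-prenylbicyclo[3.3.1]non-3-ene-2,9-dione
Conditions: Ph3PCH3Br, KOtBu, toluene, 0 → 70 °C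
Reagents that add atoms: methyltriphenylphosphonium bromide, C[P+](c1ccccc1)(c1ccccc1)c1ccccc1.[Br-]
Why: Wittig methylenation: the C7 ketone has one CH2 neighbour and is far more accessible than the C9 ketone between two quaternary carbons, and the C2 carbonyl is a deactivated vinylogous ester, so the unstabilised ylide should react at C7 only.

Step 12
Reactants: 21 5-geranyl-4-methoxy-8,8-dimethyl-7-methylene-1-prenylbicyclo[3.3.1]non-3-ene-2,9-dione; 22 1-bromo-2-methylprop-1-ene
Product: 24 5-geranyl-4-methoxy-8,8-dimethyl-1,7-endo-diprenylbicyclo[3.3.1]non-3-ene-2,9-dione, via B-alkyl borane 23 (not isolated)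
Conditions: 9-BBN, THF, 0 → 23 °C; then 22, Pd(dppf)Cl2, AsPh3, aq. K3PO4, DMF, 23 → 50 °C
Reagents that add atoms: none
Why: Hydroboration followed by B-alkyl Suzuki–Miyaura coupling: 9-BBN should add only to the 1,1-disubstituted C7 methylene, since trisubstituted alkenes react far more slowly, with boron on the terminal carbon. Hydrogen is delivered to C7 from the exo face because the endo face is covered by ring A, which sets C7 with the new CH2 group endo. Zerovalent palladium generated from Pd(dppf)Cl2 then couples the primary alkylborane 23 with 22 to complete the prenyl group.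

Step 13
Reactants: 25 3-hydroxybenzoic acid
Product: 26 tert-butyldimethylsilyl 3-(tert-butyldimethylsilyloxy)benzoate
Conditions: TBSCl, imidazole, DMF, 23 °C
Reagents that add atoms: tert-butyldimethylsilyl chloride, CC(C)(C)[Si](C)(C)Cl
Why: Double silylation of phenol and acid; the silyl ester is the direct precursor of the acid chloride under neutral conditions and the aryl silyl ether is the base-labile phenol mask needed in step 16.

Step 14
Reactants: 26 tert-butyldimethylsilyl 3-(tert-butyldimethylsilyloxy)benzoate
Product: 27 3-(tert-butyldimethylsilyloxy)benzoyl chloride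
Conditions: (COCl)2, DMF (cat.), CH2Cl2, 0 → 23 °C
Reagents that add atoms: oxalyl chloride, ClC(=O)C(Cl)=O
Why: Conversion of a silyl ester into the acid chloride by Vilsmeier-type activation proceeds without free HCl, so the aryl silyl ether should stay intact.

Step 15
Reactants: 24 5-geranyl-4-methoxy-8,8-dimethyl-1,7-endo-diprenylbicyclo[3.3.1]non-3-ene-2,9-dione; 27 3-(tert-butyldimethylsilyloxy)benzoyl chloride
Product: 29 3-[3-(tert-butyldimethylsilyloxy)benzoyl]-5-geranyl-4-methoxy-8,8-dimethyl-1,7-endo-diprenylbicyclo[3.3.1]non-3-ene-2,9-dione, via 3-lithio enone 28 (not isolated)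
Conditions: LiTMP, THF, −78 °C; then 27, −78 → −40 °C
Reagents that add atoms: none
Why: Vinyl lithiation and C-acylation: LiTMP removes the only acidic hydrogen left, C3–H between the carbonyl and the enol ether carbon, and the acid chloride acylates 28 at carbon. The product ketone is hindered and cross-conjugated and should not react further.

Step 16
Reactants: 29 3-[3-(tert-butyldimethylsilyloxy)benzoyl]-5-geranyl-4-methoxy-8,8-dimethyl-1,7-endo-diprenylbicyclo[3.3.1]non-3-ene-2,9-dione
Product: 30 (1S,5S,7S)-5-geranyl-4-hydroxy-3-(3-hydroxybenzoyl)-8,8-dimethyl-1,7-diprenylbicyclo[3.3.1]non-3-ene-2,9-dione (C7 prenyl endo)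
Conditions: LiOH, dioxane/H2O, 90 °C; then aq. HCl to pH 3, 0 °C
Reagents that add atoms: water, O
Why: Hydroxide adds to C4 of the vinylogous ester and expels methoxide (addition–elimination) and also cleaves the base-labile aryl silyl ether. The triketone is protected from retro-Claisen cleavage as its delocalised anion, and cold acidification should release 30.

## Compound list

1 | 2,2-dimethylcyclopentane-1,3-dione | CC1(C)C(=O)CCC1=O | starting material
2 | (R)-3-hydroxy-2,2-dimethylcyclopentan-1-one | O=C1CC[C@@H](O)C1(C)C | intermediate
3 | (R)-3-(tert-butyldimethylsilyloxy)-2,2-dimethylcyclopentan-1-one | O=C1CC[C@@H](O[Si](C)(C)C(C)(C)C)C1(C)C | intermediate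
4 | geranyl bromide | CC(C)=CCC/C(C)=C/CBr | starting material
5 | lithium (4R)-4-(tert-butyldimethylsilyloxy)-5,5-dimethylcyclopent-1-en-1-olate | [Li]OC1=CC[C@@H](O[Si](C)(C)C(C)(C)C)C1(C)C | intermediate
6 | (3R,5R)-3-(tert-butyldimethylsilyloxy)-5-geranyl-2,2-dimethylcyclopentan-1-one | CC(C)=CCC/C(C)=C/C[C@@H]1C[C@@H](O[Si](C)(C)C(C)(C)C)C(C)(C)C1=O | intermediate
7 | diketene | C=C1CC(=O)O1 | starting material
8 | lithium enolate of 6 (C5=C9–OLi) | CC(C)=CCC/C(C)=C/CC1=C(O[Li])C(C)(C)[C@H](O[Si](C)(C)C(C)(C)C)C1 | intermediate
9 | C5-acetoacetylated ketone as its terminal lithium enolate | CC(C)=CCC/C(C)=C/C[C@@]1(C(=O)CC(=C)O[Li])C[C@@H](O[Si](C)(C)C(C)(C)C)C(C)(C)C1=O | intermediate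
10 | (2R,3aR,7aR)-2-(tert-butyldimethylsilyloxy)-3a-geranyl-7a-hydroxy-1,1-dimethylhexahydro-1H-indene-4,6(5H)-dione | CC(C)=CCC/C(C)=C/C[C@@]12C[C@@H](O[Si](C)(C)C(C)(C)C)C(C)(C)[C@]1(O)CC(=O)CC2=O | intermediate
11 | C3 phenyliodonium ylide of 10 | CC(C)=CCC/C(C)=C/C[C@@]12C[C@@H](O[Si](C)(C)C(C)(C)C)C(C)(C)[C@]1(O)CC(=O)[C-]([I+]c3ccccc3)C2=O | intermediate
12 | 7-exo-(tert-butyldimethylsilyloxy)-5-geranyl-8,8-dimethylbicyclo[3.3.1]nonane-2,4,9-trione | CC(C)=CCC/C(C)=C/C[C@]12C[C@@H](O[Si](C)(C)C(C)(C)C)C(C)(C)[C@H](C(=O)CC1=O)C2=O | intermediate
13 | 7-exo-(tert-butyldimethylsilyloxy)-5-geranyl-4-methoxy-8,8-dimethylbicyclo[3.3.1]non-3-ene-2,9-dione | CC(C)=CCC/C(C)=C/C[C@]12C[C@@H](O[Si](C)(C)C(C)(C)C)C(C)(C)[C@H](C(=O)C=C1OC)C2=O | intermediate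
14 | 3-lithio derivative of 13 | CC(C)=CCC/C(C)=C/C[C@]12C[C@@H](O[Si](C)(C)C(C)(C)C)C(C)(C)[C@H](C(=O)C([Li])=C1OC)C2=O | intermediate
15 | 3-(trimethylsilyl) derivative of 13 | CC(C)=CCC/C(C)=C/C[C@]12C[C@@H](O[Si](C)(C)C(C)(C)C)C(C)(C)[C@H](C(=O)C([Si](C)(C)C)=C1OC)C2=O | intermediate
16 | prenyl bromide | CC(C)=CCBr | starting material
17 | 1-lithio derivative of 15 | CC(C)=CCC/C(C)=C/C[C@]12C[C@@H](O[Si](C)(C)C(C)(C)C)C(C)(C)[C@]([Li])(C(=O)C([Si](C)(C)C)=C1OC)C2=O | intermediate
18 | 7-exo-(tert-butyldimethylsilyloxy)-5-geranyl-4-methoxy-8,8-dimethyl-1-prenyl-3-(trimethylsilyl)bicyclo[3.3.1]non-3-ene-2,9-dione | CC(C)=CCC/C(C)=C/C[C@]12C[C@@H](O[Si](C)(C)C(C)(C)C)C(C)(C)[C@](CC=C(C)C)(C(=O)C([Si](C)(C)C)=C1OC)C2=O | intermediate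
19 | 5-geranyl-7-exo-hydroxy-4-methoxy-8,8-dimethyl-1-prenylbicyclo[3.3.1]non-3-ene-2,9-dione | CC(C)=CCC/C(C)=C/C[C@]12C[C@@H](O)C(C)(C)[C@](CC=C(C)C)(C(=O)C=C1OC)C2=O | intermediate
20 | 5-geranyl-4-methoxy-8,8-dimethyl-1-prenylbicyclo[3.3.1]non-3-ene-2,7,9-trione | CC(C)=CCC/C(C)=C/C[C@]12CC(=O)C(C)(C)[C@](CC=C(C)C)(C(=O)C=C1OC)C2=O | intermediate
21 | 5-geranyl-4-methoxy-8,8-dimethyl-7-methylene-1-prenylbicyclo[3.3.1]non-3-ene-2,9-dione | CC(C)=CCC/C(C)=C/C[C@]12CC(=C)C(C)(C)[C@](CC=C(C)C)(C(=O)C=C1OC)C2=O | intermediate
22 | 1-bromo-2-methylprop-1-ene | CC(C)=CBr | starting material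
23 | 7-endo-[(9-borabicyclo[3.3.1]nonan-9-yl)methyl] adduct of 21 | CC(C)=CCC/C(C)=C/C[C@]12C[C@H](CB3C4CCCC3CCC4)C(C)(C)[C@](CC=C(C)C)(C(=O)C=C1OC)C2=O | intermediate
24 | 5-geranyl-4-methoxy-8,8-dimethyl-1,7-endo-diprenylbicyclo[3.3.1]non-3-ene-2,9-dione | CC(C)=CCC/C(C)=C/C[C@]12C[C@H](CC=C(C)C)C(C)(C)[C@](CC=C(C)C)(C(=O)C=C1OC)C2=O | intermediate
25 | 3-hydroxybenzoic acid | OC(=O)c1cccc(O)c1 | starting material
26 | tert-butyldimethylsilyl 3-(tert-butyldimethylsilyloxy)benzoate | CC(C)(C)[Si](C)(C)OC(=O)c1cccc(O[Si](C)(C)C(C)(C)C)c1 | intermediate
27 | 3-(tert-butyldimethylsilyloxy)benzoyl chloride | CC(C)(C)[Si](C)(C)Oc1cccc(C(Cl)=O)c1 | intermediate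
28 | 3-lithio derivative of 24 | CC(C)=CCC/C(C)=C/C[C@]12C[C@H](CC=C(C)C)C(C)(C)[C@](CC=C(C)C)(C(=O)C([Li])=C1OC)C2=O | intermediate
29 | 3-[3-(tert-butyldimethylsilyloxy)benzoyl] derivative of 24 | CC(C)=CCC/C(C)=C/C[C@]12C[C@H](CC=C(C)C)C(C)(C)[C@](CC=C(C)C)(C(=O)C(C(=O)c3cccc(O[Si](C)(C)C(C)(C)C)c3)=C1OC)C2=O | intermediate
30 | (1S,5S,7S)-5-geranyl-4-hydroxy-3-(3-hydroxybenzoyl)-8,8-dimethyl-1,7-diprenylbicyclo[3.3.1]non-3-ene-2,9-dione | CC(C)=CCC/C(C)=C/C[C@]12C[C@H](CC=C(C)C)C(C)(C)[C@](CC=C(C)C)(C(=O)C(C(=O)c3cccc(O)c3)=C1O)C2=O | target

## Step count and least certain steps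

Total: 16 steps. Longest linear sequence: 14 steps (steps 1 to 12, 15 and 16); the acid chloride 27 is made in a two-step side branch (steps 13 and 14).

Step 4 (key step). The most likely failure is that proton transfer inside 9 to the internal diketonate outruns the aldol addition, because the C9 carbonyl then lies between two quaternary carbons. Facial selection by a silyloxy group two bonds from C5 may also be incomplete, which is why diastereomers must be separated at 10. Fallback: starting from 6, the enolate is acylated with 7 at −78 °C and quenched cold, so that the open-chain 5-acetoacetyl ketone F1 is isolated. Ring A is then closed in a separate operation by treating F1 with LiN(i-Pr)2 (2.2 equivalents), which regenerates the reactive terminal carbanion as the diketone dianion for the aldol addition to C9. This returns to the route at 10.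

Step 5. The most likely failure is oxidation at C3 without rearrangement (methoxylation or a stalled ylide), or retro-aldol opening of 10 in methanolic KOH, because C3 is far more acidic than C1. Fallback: starting from 10, LiN(i-Pr)2 (3.3 equivalents) forms the alkoxide and diketone dianion, whose terminal carbon C1 is brominated with 1,2-dibromotetrachloroethane to give the C1-bromo hydroxy dione F2. Ag2CO3 in MeCN then promotes a halohydrin semipinacol shift of C8 with loss of bromide. This returns to the route at 12.

Step 6. The most likely failure is poor regioselectivity of O-methylation, because the two dione oxygens differ only in the bridgehead substituent beside them and only the C4–O isomer can pass through step 8. Fallback: the C1 prenyl group is introduced before the ring expansion, so that the enol ether position no longer matters for reactivity.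
- Starting from 10, LiN(i-Pr)2 (3.3 equivalents) and 16 give the C1-prenylated hydroxy dione F3 by alkylation at the terminal carbon of the diketone dianion.
- PhI(OAc)2 with KOH in MeOH then shifts C8 onto the substituted C1 to give the 1-prenyl trione F4.
- TMSCHN2 gives the 4-methoxy enol ether F5 (its regioisomer serves equally well and converges in step 16).
- TBAF removes the silyl ether, and the sequence returns to the route at 19.

Step 8. The most likely failure is a slow or incomplete alkylation of the hindered bridgehead anion next to CMe2, with decomposition or allylic transposition of the electrophile. Fallback: starting from 15, the bridgehead anion is trapped with I2, a small electrophile, to give the bridgehead iodide F6. Radical allylation of F6 with allyltributylstannane and AIBN gives the C1-allyl compound F7, and cross-metathesis of F7 with 2-methylbut-2-ene and the second-generation Grubbs catalyst returns to the route at 18. If the deprotonation itself fails, the sequence through F3, F4 and F5 applies.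

Step 12. The most likely failure is slow transmetalation of the β-branched alkylborane beside a quaternary carbon, which leads to protodeboronation; excess borane may also begin to attack the trisubstituted alkenes or the C9 ketone. Fallback: starting from 21, hydroboration with 9-BBN and oxidation with NaBO3 give the 7-endo-hydroxymethyl compound F8. I2, PPh3 and imidazole convert it into the primary iodide F9, and a reductive cross-electrophile coupling of F9 with 22 (NiI2, 4,4′-di-tert-butyl-2,2′-bipyridine, zinc dust, DMA) returns to the route at 24.

## Further compounds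

F1 | step 4 | (3R,5R-derived) 5-acetoacetyl-3-(tert-butyldimethylsilyloxy)-5-geranyl-2,2-dimethylcyclopentan-1-one, open-chain triketone | CC(C)=CCC/C(C)=C/C[C@@]1(C(=O)CC(C)=O)C[C@@H](O[Si](C)(C)C(C)(C)C)C(C)(C)C1=O
F2 | step 5 | C1-bromo derivative of 10 (C1 epimers, interconverting by enolisation) | CC(C)=CCC/C(C)=C/C[C@@]12C[C@@H](O[Si](C)(C)C(C)(C)C)C(C)(C)[C@]1(O)C(Br)C(=O)CC2=O
F3 | step 6 | C1-prenyl derivative of 10 (C1 epimers) | CC(C)=CCC/C(C)=C/C[C@@]12C[C@@H](O[Si](C)(C)C(C)(C)C)C(C)(C)[C@]1(O)C(CC=C(C)C)C(=O)CC2=O
F4 | step 6 | 7-exo-(tert-butyldimethylsilyloxy)-5-geranyl-8,8-dimethyl-1-prenylbicyclo[3.3.1]nonane-2,4,9-trione | CC(C)=CCC/C(C)=C/C[C@]12C[C@@H](O[Si](C)(C)C(C)(C)C)C(C)(C)[C@](CC=C(C)C)(C(=O)CC1=O)C2=O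
F5 | step 6 | 7-exo-(tert-butyldimethylsilyloxy)-5-geranyl-4-methoxy-8,8-dimethyl-1-prenylbicyclo[3.3.1]non-3-ene-2,9-dione | CC(C)=CCC/C(C)=C/C[C@]12C[C@@H](O[Si](C)(C)C(C)(C)C)C(C)(C)[C@](CC=C(C)C)(C(=O)C=C1OC)C2=O
F6 | step 8 | 1-iodo derivative of 15 | CC(C)=CCC/C(C)=C/C[C@]12C[C@@H](O[Si](C)(C)C(C)(C)C)C(C)(C)[C@](I)(C(=O)C([Si](C)(C)C)=C1OC)C2=O
F7 | step 8 | 1-allyl derivative of 15 | CC(C)=CCC/C(C)=C/C[C@]12C[C@@H](O[Si](C)(C)C(C)(C)C)C(C)(C)[C@](CC=C)(C(=O)C([Si](C)(C)C)=C1OC)C2=O
F8 | step 12 | 5-geranyl-7-endo-(hydroxymethyl)-4-methoxy-8,8-dimethyl-1-prenylbicyclo[3.3.1]non-3-ene-2,9-dione | CC(C)=CCC/C(C)=C/C[C@]12C[C@H](CO)C(C)(C)[C@](CC=C(C)C)(C(=O)C=C1OC)C2=O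
F9 | step 12 | 5-geranyl-7-endo-(iodomethyl)-4-methoxy-8,8-dimethyl-1-prenylbicyclo[3.3.1]non-3-ene-2,9-dione | CC(C)=CCC/C(C)=C/C[C@]12C[C@H](CI)C(C)(C)[C@](CC=C(C)C)(C(=O)C=C1OC)C2=O
A1 | alternative 1 | 4-ethoxy-5-geranyl-8,8-dimethyl-7-methylene-1-prenylbicyclo[3.3.1]non-3-ene-2,9-dione | CC(C)=CCC/C(C)=C/C[C@]12CC(=C)C(C)(C)[C@](CC=C(C)C)(C(=O)C=C1OCC)C2=O
A2 | alternative 1 | 5-geranyl-2,2-dimethyl-3-methylene-1-prenylbicyclo[3.1.1]heptane-6,7-dione (achiral) | CC(C)=CCC/C(C)=C/CC12CC(=C)C(C)(C)C(CC=C(C)C)(C1=O)C2=O
A3 | alternative 2 | 8,8-dimethyl-7-methylene-1-prenylbicyclo[3.3.1]nonane-2,4,9-trione | [C@H]12CC(=C)C(C)(C)[C@](CC=C(C)C)(C(=O)CC1=O)C2=O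
A4 | alternative 2 | methyl 3,3-dimethyl-2-methylene-3-(2,4,6-trioxo-1-prenylcyclohexyl)propyl carbonate (achiral) | COC(=O)OCC(=C)C(C)(C)C1(CC=C(C)C)C(=O)CC(=O)CC1=O
A5 | alternative 3 | 30 as its aryl acetate | CC(C)=CCC/C(C)=C/C[C@]12C[C@H](CC=C(C)C)C(C)(C)[C@](CC=C(C)C)(C(=O)C(C(=O)c3cccc(OC(C)=O)c3)=C1O)C2=O
A6 | alternative 3 | 2-(3-acetoxybenzoyl)-6-geranyl-3,5-dihydroxy-6-[(2S-type) 5-methyl-2-(prop-1-en-2-yl)hex-4-en-1-yl]-4-prenylcyclohexa-2,4-dien-1-one | CC(C)=CCC/C(C)=C/C[C@]1(C[C@H](CC=C(C)C)C(C)=C)C(=O)C(C(=O)c2cccc(OC(C)=O)c2)=C(O)C(CC=C(C)C)=C1O
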